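**Plan**
- Retrosynthesis: the 3'-OH is masked as an acetate, then ring B is cut at C1'–C6' and C2'–C3' (with CO2 restored across C3'/C6'), giving a chromon-3-yl methoxyalkyne and 3-acetoxy-2-pyrone.
- The alkyne is cut at chromone C3–C(sp) into a 3-iodochromone and a methoxyethynyl metal; ring C is opened at O1–C2 to an enaminone of a 2-hydroxyacetophenone.
- Forward: ring A is bought as 3,4,5-trimethoxyphenol, ring C is closed onto it by iodocyclisation, the two-carbon ynol ether is attached by Negishi coupling, and ring B is built last by Diels–Alder addition and loss of CO2.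
- Enabling feature: in ring B, C1' (chromone), C2' (OMe) and C3' (OH) are contiguous and C4', C5', C6' are CH. This is a methoxyalkyne (C1'–C2') joined to C3–C6 of a 3-oxygenated 2-pyrone whose O1–C2 bridge leaves as CO2.
- Stereochemistry: the target has no stereocentre and no stereogenic double bond; the only selectivity to control is the regiochemistry of the cycloaddition.

Key step: step 7

Remark: the transient cycloadduct 13 forms as a racemate and is drawn as one enantiomer; both bridgehead centres vanish on aromatisation.

Step 1
Reactants: 1 3,4,5-trimethoxyphenol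
Product: 2 1-(6-hydroxy-2,3,4-trimethoxyphenyl)ethan-1-one
Conditions: AcOH, BF3·OEt2, 90 °C; then H2O
Reagents that add atoms: acetic acid, CC(=O)O
Why: BF3-mediated Friedel–Crafts (Fries-type) C-acetylation should occur at one of the two equivalent free ring positions, ortho to the hydroxyl, and the chelated ortho-hydroxy ketone is deactivated towards a second acylation.

Step 2
Reactants: 2 1-(6-hydroxy-2,3,4-trimethoxyphenyl)ethan-1-one
Product: 3 (E)-3-(dimethylamino)-1-(6-hydroxy-2,3,4-trimethoxyphenyl)prop-2-en-1-one
Conditions: Me2NCH(OMe)2, PhMe, 95 °C
Reagents that add atoms: N,N-dimethylformamide dimethyl acetal, COC(OC)N(C)C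
Why: Condensation of a methyl ketone with a formamide acetal (enaminone formation) is general for 2-hydroxyacetophenones, gives the E-enaminone and leaves the hydrogen-bonded phenol free.

Step 3
Reactants: 3 (E)-3-(dimethylamino)-1-(6-hydroxy-2,3,4-trimethoxyphenyl)prop-2-en-1-one
Product: 4 3-iodo-5,6,7-trimethoxy-4H-chromen-4-one
Conditions: I2, CHCl3, rt
Reagents that add atoms: iodine, II
Why: Iodine-mediated cyclisation of a 2-hydroxyaryl enaminone (α-iodination, attack of the phenol on the iminium carbon, loss of dimethylamine) should give the 3-iodochromone directly, the enaminone being far more reactive towards iodine than the arene.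

Step 4
Reactants: 5 2-chloro-1,1-dimethoxyethane (chloroacetaldehyde dimethyl acetal)
Product: 7 methoxyethyne (methoxyacetylene), via sodium methoxyacetylide 6 (not isolated)
Conditions: NaNH2 (3.3 equiv), liquid NH3, −33 °C; NH3 evaporated; satd aq NaCl, −70 → 0 °C; distilled into THF at −78 °C and titrated
Reagents that add atoms: none
Why: Twofold base-induced β-elimination (methanol, then hydrogen chloride) with sodium amide in liquid ammonia is the standard preparation of alkoxyacetylenes from chloroacetals, and the third equivalent of base holds the product as its acetylide until the cold aqueous quench.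

Step 5
Reactants: 7 methoxyethyne; 4 3-iodo-5,6,7-trimethoxy-4H-chromen-4-one
Product: 10 5,6,7-trimethoxy-3-(methoxyethynyl)-4H-chromen-4-one, via lithium methoxyacetylide 8 (not isolated), via methoxyethynylzinc chloride 9 (not isolated)
Conditions: 7 (1.5 equiv), n-BuLi, THF, −78 °C; ZnCl2, −78 → 0 °C; then 4, Pd(PPh3)4 (5 mol %), THF, 0 °C → rt; aq NaHCO3 work-up, Et3N-treated silica
Reagents that add atoms: none
Why: Negishi coupling of an alkoxyethynylzinc chloride with an sp2 iodide should work because the 3-iodochromone adds readily to zerovalent palladium, the zinc acetylide is too weak a nucleophile to attack C2 of the chromone, and the non-acidic work-up spares the ynol ether.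

Step 6
Reactants: 11 3-hydroxy-2H-pyran-2-one
Product: 12 2-oxo-2H-pyran-3-yl acetate
Conditions: Ac2O, pyridine, DMAP (cat.), CH2Cl2, 0 °C → rt
Reagents that add atoms: acetic anhydride, CC(=O)OC(C)=O
Why: O-Acylation of the enolic 3-hydroxyl under nucleophilic catalysis removes the acidic proton that would otherwise add across the ynol ether in the next step.

Step 7
Reactants: 10 5,6,7-trimethoxy-3-(methoxyethynyl)-4H-chromen-4-one; 12 2-oxo-2H-pyran-3-yl acetate
Product: 14 2-methoxy-3-(5,6,7-trimethoxy-4-oxo-4H-chromen-3-yl)phenyl acetate, via bridged lactone cycloadduct 13 (not isolated)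
Conditions: 12 (3 equiv), degassed PhMe (0.5 M), sealed tube, 120–130 °C (−CO2)
Reagents that add atoms: none
Why: Proposed new method: the electron-rich methoxyalkyne of 10 and the electron-poor diene C3=C4–C5=C6 of pyrone 12 should combine in an asynchronous inverse-electron-demand Diels–Alder reaction, in which the nucleophilic alkyne carbon (the one bonded to chromone C3) attacks the vinylogous-ester terminus C6 of the pyrone and the methoxy-bearing carbon closes onto C3; the closest known reactions are the cycloaddition–decarboxylation benzannulations of 2-pyrones with ynamines, alkynylboronates and other alkynes, and the additions of ketene acetals to 3-substituted 2-pyrones. Ring B is closed as a six-membered carbocycle by intermolecular [4+2] cycloaddition (bonds C1'–C6' and C2'–C3'), giving the 2-oxabicyclo[2.2.2]octadienone 13, whose O–C(=O) bridge then leaves as CO2 in an irreversible retro-[4+2] step that aromatises the ring. No stereocentre is created in the product, since the two bridgeheads of 13 become aromatic carbons. The selectivity needed is regiochemical, methoxy next to acetoxy, and it should be secured because the polarisation of the ynol ether (nucleophilic at the carbon remote from oxygen) matches the electrophilic C6 of the pyrone, while the bulky chromonyl group is also kept away from the acetoxy-bearing C3. The O-methyl group carries no β-hydrogen, so the retro-ene fragmentation to a ketene that limits ethyl and tert-butyl ynol ethers on heating is closed, and the acetate keeps the pyrone free of an acidic OH while delivering the two ring B oxygens already differentiated.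

Step 8
Reactants: 14 2-methoxy-3-(5,6,7-trimethoxy-4-oxo-4H-chromen-3-yl)phenyl acetate
Product: 15 3-(3-hydroxy-2-methoxyphenyl)-5,6,7-trimethoxy-4H-chromen-4-one
Conditions: K2CO3 (0.3 equiv), MeOH, 0 °C → rt; aq NH4Cl
Reagents that add atoms: none
Why: Base-catalysed transesterification of the aryl acetate with methanol is fast at low temperature, whereas the four methyl ethers and the chromone ring should be inert to catalytic carbonate over a short reaction time.

**Compound list**
1 | 3,4,5-trimethoxyphenol | COc1cc(O)cc(OC)c1OC | starting material
2 | 1-(6-hydroxy-2,3,4-trimethoxyphenyl)ethan-1-one | CC(=O)c1c(O)cc(OC)c(OC)c1OC | intermediate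
3 | (E)-3-(dimethylamino)-1-(6-hydroxy-2,3,4-trimethoxyphenyl)prop-2-en-1-one | CN(C)/C=C/C(=O)c1c(O)cc(OC)c(OC)c1OC | intermediate
4 | 3-iodo-5,6,7-trimethoxy-4H-chromen-4-one | COc1cc2occ(I)c(=O)c2c(OC)c1OC | intermediate
5 | 2-chloro-1,1-dimethoxyethane (chloroacetaldehyde dimethyl acetal) | COC(CCl)OC | starting material
6 | sodium methoxyacetylide | [Na+].[C-]#COC | intermediate
7 | methoxyethyne (methoxyacetylene) | C#COC | intermediate
8 | lithium methoxyacetylide | [Li]C#COC | intermediate
9 | methoxyethynylzinc chloride | COC#C[Zn]Cl | intermediate
10 | 5,6,7-trimethoxy-3-(methoxyethynyl)-4H-chromen-4-one | COC#Cc1coc2cc(OC)c(OC)c(OC)c2c1=O | intermediate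
11 | 3-hydroxy-2H-pyran-2-one | Oc1cccoc1=O | starting material
12 | 2-oxo-2H-pyran-3-yl acetate | CC(=O)Oc1cccoc1=O | intermediate
13 | 8-methoxy-3-oxo-7-(5,6,7-trimethoxy-4-oxo-4H-chromen-3-yl)-2-oxabicyclo[2.2.2]octa-5,7-dien-4-yl acetate (racemic, one enantiomer drawn) | CC(=O)O[C@@]12C=C[C@@H](OC1=O)C(c1coc3cc(OC)c(OC)c(OC)c3c1=O)=C2OC | intermediate
14 | 2-methoxy-3-(5,6,7-trimethoxy-4-oxo-4H-chromen-3-yl)phenyl acetate | COc1cc2occ(-c3cccc(OC(C)=O)c3OC)c(=O)c2c(OC)c1OC | intermediate
15 | 3-(3-hydroxy-2-methoxyphenyl)-5,6,7-trimethoxy-4H-chromen-4-one | COc1cc2occ(-c3cccc(O)c3OC)c(=O)c2c(OC)c1OC | target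

**Step count**
Total: 8 steps. Longest linear sequence: 6 steps (1 → 2 → 3 → 4 → 10 → 14 → 15; steps 1, 2, 3, 5, 7, 8). Steps 4 and 6 are side branches.

**Steps most likely to fail**

Step 7. The cycloaddition may be too slow for an aryl-conjugated ynol ether. Thermal oligomerisation, acid-induced hydration of the alkyne, or bonding at the wrong alkyne carbon could then take over before ring B forms. The fallback uses known chemistry and forms the C3–C1' bond instead of ring B; it sets out from 4 and comes back to the route at 15. Purchased 3-bromo-2-methoxyphenol F1 is converted by Miyaura borylation (B2pin2, PdCl2(dppf), KOAc, dioxane, 90 °C) into 2-methoxy-3-(4,4,5,5-tetramethyl-1,3,2-dioxaborolan-2-yl)phenol F2. Suzuki–Miyaura coupling of F2 with 4 (Pd(PPh3)4, aq Na2CO3, DME, 80 °C) should then give 15 directly, the free phenol being tolerated.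

Step 5. Zinc halide in the flask may promote hydration, oligomerisation or carbonyl-oxygen cyclisation of the ynol ether, and part of the acetylide may add to C2 of the chromone and open ring C. The fallback uses an isolated, neutral tin acetylide; it sets out from 7 (through 8) and 4 and comes back at 10. Acetylide 8, made as in step 5, is quenched with Bu3SnCl (THF, −78 °C → rt) and distilled to give tributyl(methoxyethynyl)stannane F3. Stille coupling of F3 with 4 (PdCl2(PPh3)2, Et4NCl, DMF, rt → 50 °C) should deliver 10 without Lewis-acidic zinc salts or a free carbanion.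

Step 4. Loss of the low-boiling, polymerisation-prone alkyne during distillation and storage may leave too little titrated reagent for the coupling. The fallback never liberates the free alkyne; it replaces 5 by purchased trichloroethene F4 and comes back at 8. F4 with NaOMe in MeOH at reflux (base-induced elimination–addition) should give distillable (E)-1,2-dichloro-1-methoxyethene F5. F5 with n-BuLi (2 equiv, THF, −78 °C) should give 8 by deprotonation, loss of chloride and chlorine–lithium exchange, and 8 then enters step 5 at the ZnCl2 stage.

**Further compounds**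
F1 | step 7 | 3-bromo-2-methoxyphenol | COc1c(O)cccc1Br
F2 | step 7 | 2-methoxy-3-(4,4,5,5-tetramethyl-1,3,2-dioxaborolan-2-yl)phenol | COc1c(O)cccc1B1OC(C)(C)C(C)(C)O1
F3 | step 5 | tributyl(methoxyethynyl)stannane | CCCC[Sn](CCCC)(CCCC)C#COC
F4 | step 4 | trichloroethene | ClC=C(Cl)Cl
F5 | step 4 | (E)-1,2-dichloro-1-methoxyethene | Cl/C=C(/Cl)OC
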